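**Retrosynthetic overview**

1. Feature: ring B (C5–C10) with the flanking C4 is a hidden verbenone. C4 (CMe2), C5 and C10 (angular CH3) are the CMe2 bridge, a bridgehead and the methyl-bearing enone carbon of (1R,5R)-verbenone; C6, C7, C8 and C9 are its CH2 bridge, second bridgehead, carbonyl and α-carbon.
2. Key disconnection C3–C4: ionising the cyclobutane bond C7–C4 releases ring B, and a silyl enol ether arm (C1–C3) on C10 catches the C4 cation to close ring A (ring B first, ring A second).
3. Before: C10 by conjugate addition of a methallyl group anti to the CMe2 bridge, C11 by enolate alkylation with benzyl chloromethyl ether, then ozonolysis and kinetic silylation of the arm.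
4. After: C2 deoxygenation with C8 masked, C9 equilibration, Δ7 enol triflate and methyl coupling (11-O-benzyldrimenol), then OsO4, C7 oxidation, C6 Rubottom oxidation/acetylation and reduction to 7β-OH.
5. End: debenzylation, C11 aldehyde, Wittig reaction with the acetonyl ylide for the E-enone.

Key step: step 5

Assumption: the enolate alkylation of step 2 is drawn anti to the CMe2 bridge, which places the C11 arm 9α; the route does not depend on this because C9 is equilibrated in step 8. Labdane/drimane numbering is used from compound 10 on.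

**Step 1**
Reactants: 1 (1R,5R)-verbenone; 2 2-methylallylmagnesium chloride
Product: 3 4,6,6-trimethyl-4-(2-methylallyl)-2-(trimethylsilyloxy)bicyclo[3.1.1]hept-2-ene (methallyl anti to the CMe2 bridge)
Conditions: CuBr·SMe2 (1.5 equiv), Me3SiCl (3 equiv), THF, −78 °C; Et3N, aq. NaHCO3
Reagents that add atoms: chlorotrimethylsilane, C[Si](C)(C)Cl
Why: Me3SiCl-accelerated conjugate addition of the allylic copper reagent should deliver the methallyl group to the β-carbon from the face anti to the CMe2 bridge, whose inward methyl shields the other face, and so set the quaternary centre that becomes C10.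

**Step 2**
Reactants: 3 silyl enol ether; 4 benzyl chloromethyl ether
Product: 6 3-(benzyloxymethyl)-4,6,6-trimethyl-4-(2-methylallyl)bicyclo[3.1.1]heptan-2-one (CH2OBn cis to the methallyl group; both anti to the CMe2 bridge), via lithium enolate 5 (not isolated)
Conditions: MeLi, THF, 0 °C; then 4, −78 → −30 °C
Reagents that add atoms: none
Why: MeLi cleaves the silyl enol ether to the regiodefined lithium enolate (Stork–House), and its C-alkylation by the reactive α-chloro ether should again occur anti to the CMe2 bridge, which gives the future C9 centre in the configuration that step 8 corrects.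

**Step 3**
Reactants: 6 methallyl ketone
Product: 7 3-(benzyloxymethyl)-4,6,6-trimethyl-4-(2-oxopropyl)bicyclo[3.1.1]heptan-2-one
Conditions: O3, CH2Cl2–MeOH, −78 °C (stopped at first excess); Me2S, −78 °C → rt
Reagents that add atoms: ozone, [O-][O+]=O
Why: Ozonolysis with reductive work-up cleaves the 1,1-disubstituted alkene much faster than it attacks the benzyl ether and gives the methyl ketone whose carbons become C1–C3.

**Step 4**
Reactants: 7 diketone
Product: 9 3-(benzyloxymethyl)-4,6,6-trimethyl-4-[2-(trimethylsilyloxy)allyl]bicyclo[3.1.1]heptan-2-one, via lithium enolate 8 (not isolated)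
Conditions: LDA (1.1 equiv) premixed with Me3SiCl (3 equiv), THF, −78 °C; Et3N, pentane, filtration
Reagents that add atoms: chlorotrimethylsilane, C[Si](C)(C)Cl
Why: Kinetic deprotonation takes the unhindered methyl group (the ring ketone has only a shielded tertiary α-H and a non-enolisable bridgehead), and the internal Me3SiCl quench traps the terminal enolate before it can add to the ring ketone in an aldol reaction.

**Step 5**
Reactants: 9 silyl enol ether ketone
Product: 10 9α-(benzyloxymethyl)-4,4,10β-trimethyl-8-(trimethylsilyloxy)-trans-octal-7-en-2-one (5α-H)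
Conditions: Me3SiOTf (0.3 equiv), 2,6-di-tert-butyl-4-methylpyridine (0.1 equiv), CH2Cl2, −78 → −20 °C; Et3N, pH 7 buffer
Reagents that add atoms: none
Why: Proposed new method: Me3SiOTf silylates the C8 carbonyl, the cyclobutane bond C7–C4 (held nearly parallel to the carbonyl π system) ionises with loss of the four-ring strain to give the C7=C8 silyl enol ether and a tertiary cation at C4, the terminal enol ether carbon C3 adds to C4, and the C2 silyloxocarbenium returns Me3Si+ to triflate, so the overall change is an isomerisation that turns over the silyl triflate. The closest known reactions are the Me3SiI- or BF3·OEt2-promoted fragmentation of nopinone- and verbanone-type cyclobutyl ketones to p-menthenyl cations and the Lewis acid tert-alkylation of silyl enol ethers (Reetz, Mukaiyama type), which have not been merged in one operation. Ring A closes in a 6-endo-trig attack of the enol ether double bond on the exocyclic cation through a chair-like transition state with both arms equatorial on the half-chair of ring B. No stereocentre is created: C5 and C10 come unchanged from 9 and, since the cation arm on C5 and the nucleophilic arm on C10 are trans (set in step 1), only the trans ring fusion is accessible, while C9 is a spectator. The step needs fragmentation to outrun Mukaiyama aldol addition of the arm to the silylated C8 carbonyl and C–C capture to outrun proton loss from C4; the first rests on the hindered C8 (flanked by the bridgehead and the substituted C9) and on irreversible strain release against a reversible congested aldol, the second on the six-membered chair closure, the pyridine buffer and the low temperature. The 9α-benzyloxymethyl group is trans to the cation arm and cannot reach C4, so ether participation is not expected.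

**Step 6**
Reactants: 10 enol silane ketone
Product: 11 9α-(benzyloxymethyl)-8,8-(ethylenedioxy)-4,4,10β-trimethyl-trans-decalin-2-one
Conditions: ethylene glycol (5 equiv), PPTS (0.1 equiv), benzene, reflux, Dean–Stark
Reagents that add atoms: ethylene glycol, OCCO
Why: Acid-catalysed protodesilylation and dioxolane formation should be selective for C8, because a ketal oxygen at C2 would be syn-axial to both the C10 and the 4β methyl groups whereas at C8 it meets only the C10 methyl.

**Step 7**
Reactants: 11 keto ketal
Product: 13 9α-(benzyloxymethyl)-8,8-(ethylenedioxy)-4,4,10β-trimethyl-trans-decalin (11-benzyloxy-9-epi-12-nordriman-8-one ethylene ketal), via C2 hydrazone 12 (not isolated)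
Conditions: N2H4·H2O, KOH, diethylene glycol, 130 °C then 200 °C
Reagents that add atoms: none
Why: Wolff–Kishner reduction (Huang–Minlon) removes the C2 carbonyl through its hydrazone, which can form at this hindered position because the carbon stays sp2, and the ketal and benzyl ether tolerate hot KOH.

**Step 8**
Reactants: 13 ketal
Product: 15 11-benzyloxy-12-nordriman-8-one (9β-CH2OBn; 9α-H), via 9-epi ketone 14 (not isolated)
Conditions: 2 M HCl, THF, 40 °C; extractive work-up; then BnONa (0.3 equiv), BnOH–THF, 40 °C
Reagents that add atoms: water, O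
Why: Acid hydrolysis of the dioxolane returns the C8 ketone and base-mediated enolisation–reprotonation (epimerisation) should move the C11 arm from the axial 9α to the equatorial 9β position, while benzyl alcohol with its own alkoxide makes any E1cB loss and re-addition of benzyloxide degenerate.

**Step 9**
Reactants: 15 ketone
Product: 17 11-benzyloxy-12-nordrim-7-en-8-yl trifluoromethanesulfonate, via lithium enolate 16 (not isolated)
Conditions: LDA, THF, −78 °C; PhNTf2, −78 → 0 °C
Reagents that add atoms: N-phenylbis(trifluoromethanesulfonimide), O=S(=O)(N(c1ccccc1)S(=O)(=O)C(F)(F)F)C(F)(F)F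
Why: Kinetic enolate formation removes the accessible axial 7α-H and not the neopentyl tertiary H-9, and O-triflation fixes the Δ7 enol triflate.

**Step 10**
Reactants: 17 enol triflate
Product: 18 11-O-benzyldrimenol (11-benzyloxydrim-7-ene)
Conditions: MeMgBr (1.5 equiv), Fe(acac)3 (5 mol%), THF–NMP, −30 → 0 °C
Reagents that add atoms: methylmagnesium bromide, C[Mg]Br
Why: Iron-catalysed Kumada-type cross-coupling of the alkenyl triflate with the methyl Grignard reagent installs the C8 methyl group and keeps the alkene at C7–C8.

**Step 11**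
Reactants: 18 alkene
Product: 19 11-benzyloxydrimane-7α,8α-diol
Conditions: OsO4 (5 mol%), NMO, acetone–H2O, rt
Reagents that add atoms: N-methylmorpholine N-oxide, C[N+]1([O-])CCOCC1; water, O
Why: Upjohn dihydroxylation should occur on the α face, opposite the axial C10 methyl, and set 8α-OH with the 8β-methyl group together with a provisional 7α-OH.

**Step 12**
Reactants: 19 diol
Product: 20 11-benzyloxy-8α-hydroxydriman-7-one
Conditions: IBX, DMSO, rt
Reagents that add atoms: none
Why: IBX oxidises the secondary C7 alcohol of the vicinal diol to the ketone without glycol cleavage and cannot touch the tertiary 8α-OH.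

**Step 13**
Reactants: 20 α-ketol
Product: 21 11-benzyloxy-7,8α-bis(trimethylsilyloxy)drim-6-ene
Conditions: Me3SiOTf (3 equiv), Et3N (5 equiv), CH2Cl2, 0 °C → rt
Reagents that add atoms: trimethylsilyl trifluoromethanesulfonate, C[Si](C)(C)OS(=O)(=O)C(F)(F)F
Why: Soft enolisation/silylation can enolise only toward C6 because C8 is quaternary, and it caps the tertiary alcohol at the same time, which blocks α-ketol rearrangement in the next step.

**Step 14**
Reactants: 21 silyl enol ether
Product: 23 11-benzyloxy-6α,8α-dihydroxydriman-7-one, via bis(silyloxy) ketone 22 (not isolated)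
Conditions: mCPBA, NaHCO3, CH2Cl2, −20 → 0 °C; then 1 M HCl, THF, 0 °C
Reagents that add atoms: 3-chloroperoxybenzoic acid, O=C(OO)c1cccc(Cl)c1
Why: In this Rubottom oxidation the peracid should epoxidise the enol ether on the α face (the β face of C6 is screened by the axial C10, C8 and 4β methyl groups), silyl migration gives the 6α-silyloxy ketone and mild acid removes both silyl groups.

**Step 15**
Reactants: 23 dihydroxy ketone
Product: 24 6α-acetoxy-11-benzyloxy-8α-hydroxydriman-7-one
Conditions: Ac2O, pyridine, DMAP (cat.), CH2Cl2, 0 °C → rt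
Reagents that add atoms: acetic anhydride, CC(=O)OC(C)=O
Why: DMAP-catalysed acylation acetylates the secondary 6α-OH while the hindered tertiary 8α-OH should not react at room temperature.

**Step 16**
Reactants: 24 acetoxy ketone
Product: 25 6α-acetoxy-11-benzyloxydrimane-7β,8α-diol
Conditions: NaBH4, MeOH–CH2Cl2, −40 °C; AcOH quench
Reagents that add atoms: none
Why: Borohydride reduction should proceed by axial attack on the α face (the equatorial β approach is blocked by the axial 8β-methyl group) and give the equatorial 7β-alcohol, while low temperature and the acidic quench limit acetyl migration from O6 to O7.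

**Step 17**
Reactants: 25 benzyl ether
Product: 26 6α-acetoxydrimane-7β,8α,11-triol
Conditions: H2 (1 atm), Pd/C, EtOAc, rt
Reagents that add atoms: none
Why: Catalytic hydrogenolysis cleaves the benzyl ether and frees the primary C11 alcohol, and no other group in the molecule is reducible.

**Step 18**
Reactants: 26 triol
Product: 27 6α-acetoxy-7β,8α-dihydroxydriman-11-al
Conditions: TEMPO (10 mol%), PhI(OAc)2 (1.2 equiv), CH2Cl2, rt
Reagents that add atoms: none
Why: The oxoammonium-mediated oxidation is selective for the primary alcohol over the hindered secondary 7β-OH and the tertiary 8α-OH and stops at the aldehyde.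

**Step 19**
Reactants: 27 aldehyde; 28 1-(triphenylphosphoranylidene)propan-2-one
Product: 29 (E)-6α-acetoxy-7β,8α-dihydroxy-14,15-dinorlabd-11-en-13-one (CNP0136046.1)
Conditions: 28 (3 equiv), toluene, 90 °C
Reagents that add atoms: none
Why: Wittig olefination with the stabilised acetonyl ylide should give the E-enone under neutral conditions that leave the acetate, the diol and C9 untouched.

**Compound list**

1 | (1R,5R)-verbenone | O=C1C=C(C)[C@H]2C[C@@H]1C2(C)C | starting material
2 | 2-methylallylmagnesium chloride | C=C(C)C[Mg]Cl | starting material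
3 | 4,6,6-trimethyl-4-(2-methylallyl)-2-(trimethylsilyloxy)bicyclo[3.1.1]hept-2-ene (bridgeheads as in 1; methallyl anti to the CMe2 bridge) | C[Si](C)(C)OC1=C[C@@](C)(CC(C)=C)[C@H]2C[C@@H]1C2(C)C | intermediate
4 | benzyl chloromethyl ether | ClCOCc1ccccc1 | starting material
5 | lithium enolate of 4,6,6-trimethyl-4-(2-methylallyl)bicyclo[3.1.1]heptan-2-one | [Li]OC1=C[C@@](C)(CC(C)=C)[C@H]2C[C@@H]1C2(C)C | intermediate (not isolated)
6 | 3-(benzyloxymethyl)-4,6,6-trimethyl-4-(2-methylallyl)bicyclo[3.1.1]heptan-2-one (CH2OBn and methallyl cis, both anti to the CMe2 bridge) | O=C1[C@@H](COCc2ccccc2)[C@@](C)(CC(C)=C)[C@H]3C[C@@H]1C3(C)C | intermediate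
7 | 3-(benzyloxymethyl)-4,6,6-trimethyl-4-(2-oxopropyl)bicyclo[3.1.1]heptan-2-one | O=C1[C@@H](COCc2ccccc2)[C@@](C)(CC(C)=O)[C@H]3C[C@@H]1C3(C)C | intermediate
8 | terminal lithium enolate of the methyl ketone of 7 | O=C1[C@@H](COCc2ccccc2)[C@@](C)(CC(=C)O[Li])[C@H]3C[C@@H]1C3(C)C | intermediate (not isolated)
9 | 3-(benzyloxymethyl)-4,6,6-trimethyl-4-[2-(trimethylsilyloxy)allyl]bicyclo[3.1.1]heptan-2-one (key-step precursor) | O=C1[C@@H](COCc2ccccc2)[C@@](C)(CC(=C)O[Si](C)(C)C)[C@H]3C[C@@H]1C3(C)C | intermediate
10 | 9α-(benzyloxymethyl)-4,4,10β-trimethyl-8-(trimethylsilyloxy)-trans-octal-7-en-2-one (5α-H; key-step product) | C(OCc3ccccc3)[C@@H]1C(O[Si](C)(C)C)=CC[C@H]2C(C)(C)CC(=O)C[C@@]21C | intermediate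
11 | 9α-(benzyloxymethyl)-8,8-(ethylenedioxy)-4,4,10β-trimethyl-trans-decalin-2-one | C(OCc3ccccc3)[C@@H]1C4(OCCO4)CC[C@H]2C(C)(C)CC(=O)C[C@@]21C | intermediate
12 | C2 hydrazone of 11 | C(OCc3ccccc3)[C@@H]1C4(OCCO4)CC[C@H]2C(C)(C)CC(=NN)C[C@@]21C | intermediate (not isolated)
13 | 11-benzyloxy-9-epi-12-nordriman-8-one ethylene ketal | C(OCc3ccccc3)[C@@H]1C4(OCCO4)CC[C@H]2C(C)(C)CCC[C@@]21C | intermediate
14 | 11-benzyloxy-9-epi-12-nordriman-8-one (9α-CH2OBn) | C(OCc3ccccc3)[C@@H]1C(=O)CC[C@H]2C(C)(C)CCC[C@@]21C | intermediate (not isolated)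
15 | 11-benzyloxy-12-nordriman-8-one (9β-CH2OBn, 9α-H) | C(OCc3ccccc3)[C@H]1C(=O)CC[C@H]2C(C)(C)CCC[C@@]21C | intermediate
16 | lithium Δ7-enolate of 15 | C(OCc3ccccc3)[C@H]1C(O[Li])=CC[C@H]2C(C)(C)CCC[C@@]21C | intermediate (not isolated)
17 | 11-benzyloxy-12-nordrim-7-en-8-yl trifluoromethanesulfonate | C(OCc3ccccc3)[C@H]1C(OS(=O)(=O)C(F)(F)F)=CC[C@H]2C(C)(C)CCC[C@@]21C | intermediate
18 | 11-O-benzyldrimenol | C(OCc3ccccc3)[C@H]1C(C)=CC[C@H]2C(C)(C)CCC[C@@]21C | intermediate
19 | 11-benzyloxydrimane-7α,8α-diol | C(OCc3ccccc3)[C@H]1[C@](C)(O)[C@H](O)C[C@H]2C(C)(C)CCC[C@@]21C | intermediate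
20 | 11-benzyloxy-8α-hydroxydriman-7-one | C(OCc3ccccc3)[C@H]1[C@](C)(O)C(=O)C[C@H]2C(C)(C)CCC[C@@]21C | intermediate
21 | 11-benzyloxy-7,8α-bis(trimethylsilyloxy)drim-6-ene | C(OCc3ccccc3)[C@H]1[C@](C)(O[Si](C)(C)C)C(O[Si](C)(C)C)=C[C@H]2C(C)(C)CCC[C@@]21C | intermediate
22 | 11-benzyloxy-6α,8α-bis(trimethylsilyloxy)driman-7-one | C(OCc3ccccc3)[C@H]1[C@](C)(O[Si](C)(C)C)C(=O)[C@H](O[Si](C)(C)C)[C@H]2C(C)(C)CCC[C@@]21C | intermediate (not isolated)
23 | 11-benzyloxy-6α,8α-dihydroxydriman-7-one | C(OCc3ccccc3)[C@H]1[C@](C)(O)C(=O)[C@H](O)[C@H]2C(C)(C)CCC[C@@]21C | intermediate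
24 | 6α-acetoxy-11-benzyloxy-8α-hydroxydriman-7-one | C(OCc3ccccc3)[C@H]1[C@](C)(O)C(=O)[C@H](OC(C)=O)[C@H]2C(C)(C)CCC[C@@]21C | intermediate
25 | 6α-acetoxy-11-benzyloxydrimane-7β,8α-diol | C(OCc3ccccc3)[C@H]1[C@](C)(O)[C@@H](O)[C@H](OC(C)=O)[C@H]2C(C)(C)CCC[C@@]21C | intermediate
26 | 6α-acetoxydrimane-7β,8α,11-triol | OC[C@H]1[C@](C)(O)[C@@H](O)[C@H](OC(C)=O)[C@H]2C(C)(C)CCC[C@@]21C | intermediate
27 | 6α-acetoxy-7β,8α-dihydroxydriman-11-al | O=C[C@H]1[C@](C)(O)[C@@H](O)[C@H](OC(C)=O)[C@H]2C(C)(C)CCC[C@@]21C | intermediate
28 | 1-(triphenylphosphoranylidene)propan-2-one | CC(=O)C=P(c1ccccc1)(c1ccccc1)c1ccccc1 | starting material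
29 | (E)-6α-acetoxy-7β,8α-dihydroxy-14,15-dinorlabd-11-en-13-one (CNP0136046.1) | CC(=O)/C=C/[C@H]1[C@](C)(O)[C@@H](O)[C@H](OC(C)=O)[C@H]2C(C)(C)CCC[C@@]21C | target

**Step count**

Total steps: 19. Longest linear sequence: 19 (the route is linear from 1).

**Steps most likely to fail**

Step 5 (key step). The silylated C8 carbonyl may be intercepted by the pendant enol ether in a Mukaiyama aldol addition before the cyclobutane ionises, or the C4 cation may lose a proton instead of closing ring A. The fallback sets out from 9 and comes back at 10 by separating the two events. Iodotrimethylsilane (Me3SiCl/NaI, MeCN–CH2Cl2, −40 °C, short contact to spare the benzyl ether) effects the known iodide-assisted cleavage of pinane-type cyclobutyl ketones and stores the cation as a covalent halide, the ring-opened tertiary iodide 6-(benzyloxymethyl)-4-(2-iodopropan-2-yl)-5-methyl-1-(trimethylsilyloxy)-5-[2-(trimethylsilyloxy)allyl]cyclohexene F1. F1 is then ionised under the known conditions for tert-alkylation of silyl enol ethers (ZnI2 cat. or TiCl4, CH2Cl2, −40 °C), where only the C3 terminus can reach C4, to give 10.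

Step 8. The equatorial preference at C9 may be too small for clean equilibration, or enolisation toward C9 may end in net E1cB loss of benzyl alcohol. The fallback sets out from 14 and comes back at 15. The elimination is made deliberate (DBU, toluene, 80 °C) and gives the exocyclic enone 12-nordrim-9(11)-en-8-one F2. Benzyl alcohol is then added back in an oxa-Michael reaction (BnOH, BnONa cat., THF, −20 °C, quenched early), in which the C8–C9 enolate is protonated on the α face, axially and opposite the C10 methyl group, so that C9 is set under kinetic control and not by an equilibrium.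

Step 19. Slow olefination of the neopentyl-type aldehyde may let C9 epimerisation, retro-aldol cleavage of the C8–C9 bond or acetyl migration take over under the basic ylide at high temperature. The fallback sets out from 27 and comes back at 29. The aldehyde is methylenated under non-basic conditions with the Zn/CH2Br2/TiCl4 reagent (Takai–Lombardo) to the C9 vinyl compound 6α-acetoxy-13,14,15,16-tetranorlabd-11-ene-7β,8α-diol F3, and cross-metathesis of F3 with methyl vinyl ketone (second-generation Hoveyda–Grubbs catalyst, CH2Cl2, 40 °C) should give the E-enone 29.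

**Further compounds**

F1 | step 5 | 6-(benzyloxymethyl)-4-(2-iodopropan-2-yl)-5-methyl-1-(trimethylsilyloxy)-5-[2-(trimethylsilyloxy)allyl]cyclohexene | C(OCc3ccccc3)[C@@H]1C(O[Si](C)(C)C)=CC[C@@H](C(C)(C)I)[C@]1(C)CC(=C)O[Si](C)(C)C
F2 | step 8 | 12-nordrim-9(11)-en-8-one | C=C1C(=O)CC[C@H]2C(C)(C)CCC[C@@]21C
F3 | step 19 | 6α-acetoxy-13,14,15,16-tetranorlabd-11-ene-7β,8α-diol | C=C[C@H]1[C@](C)(O)[C@@H](O)[C@H](OC(C)=O)[C@H]2C(C)(C)CCC[C@@]21C
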